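**Retrosynthetic overview**
1. Target 14 ⇐ 13 by a last-step allylic C–H oxidation of the purchased cyclohexene ring to the enone.
2. 13 ⇐ 10: the 1,2-dioxane is closed through the C3–O bond, a tertiary alkylperoxide opening a cis-β-lactone at C4 with inversion (the new step).
3. 10 ⇐ 9: the C6–O bond comes from cobalt-catalysed hydroperoxysilylation of a 1,1-disubstituted alkene.
4. 9 ⇐ 7 + 8: the cis-β-lactone (C2 and the C3 precursor) comes from a catalytic asymmetric ketene–aldehyde cyclocondensation.
5. 7 ⇐ 1 + 2 by enolate alkylation, methylenation and partial reduction. Ring order: cyclohexene bought, oxetanone in step 4, 1,2-dioxane in step 6.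

Assumption: the target SMILES is read as (2R,3R,6R), and dihydro-β-ionone (1) is bought as the commercial fragrance chemical.

Note on C6: step 5 creates C6 through a planar tertiary radical, so C6 is not controlled. Compounds 10, 11 and 12 are each an about 1:1 pair of C6 epimers, drawn without a C6 descriptor. Both epimers cyclise in step 6. Compound 13 is the 6R isomer only; its 6S epimer is separated by chromatography in step 6 and discarded, which costs about half the material at that point.

**Step 1**
Reactants: 1 dihydro-β-ionone [4-(2,6,6-trimethylcyclohex-1-en-1-yl)butan-2-one]; 2 ethyl bromoacetate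
Product: 4 ethyl 4-oxo-6-(2,6,6-trimethylcyclohex-1-en-1-yl)hexanoate, via terminal lithium enolate 3 (not isolated)
Conditions: LiN(iPr)2 (1.05 equiv), THF, −78 °C; then 2 (1.2 equiv), N,N′-dimethylpropyleneurea, −78 → 0 °C
Reagents that add atoms: none
Why: The hindered amide base deprotonates the methyl ketone kinetically at the methyl group and the less substituted enolate is alkylated by the α-bromo ester (enolate alkylation); no stereocenter is formed.

**Step 2**
Reactants: 4 ethyl 4-oxo-6-(2,6,6-trimethylcyclohex-1-en-1-yl)hexanoate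
Product: 5 ethyl 4-methylidene-6-(2,6,6-trimethylcyclohex-1-en-1-yl)hexanoate
Conditions: Ph3PCH3Br (1.3 equiv), KN(SiMe3)2 (1.25 equiv), THF, 0 °C; then 4, −78 °C → rt
Reagents that add atoms: methyltriphenylphosphonium bromide, C[P+](c1ccccc1)(c1ccccc1)c1ccccc1.[Br-]
Why: Wittig methylenation, in which the non-stabilised ylide (made with no excess base) reacts with the ketone far faster than with the ester; no stereocenter is formed.

**Step 3**
Reactants: 5 ethyl 4-methylidene-6-(2,6,6-trimethylcyclohex-1-en-1-yl)hexanoate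
Product: 7 4-methylidene-6-(2,6,6-trimethylcyclohex-1-en-1-yl)hexanal, via aluminium hemiacetal 6 (not isolated)
Conditions: iBu2AlH (1.1 equiv), CH2Cl2, −78 °C; then MeOH, aq. KNaC4H4O6
Reagents that add atoms: none
Why: Partial ester reduction, in which the tetrahedral aluminium hemiacetal persists at −78 °C and releases the aldehyde only on work-up; both alkenes are inert.

**Step 4**
Reactants: 7 4-methylidene-6-(2,6,6-trimethylcyclohex-1-en-1-yl)hexanal; 8 propanoyl chloride
Product: 9 (3R,4S)-3-methyl-4-[3-methylidene-5-(2,6,6-trimethylcyclohex-1-en-1-yl)pentyl]oxetan-2-one (cis)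
Conditions: 8 (2 equiv), O-trimethylsilylquinine (10 mol%), LiClO4 (2 equiv), iPr2NEt (2.5 equiv), CH2Cl2/Et2O, −78 °C
Reagents that add atoms: none
Why: Catalytic asymmetric acyl halide–aldehyde cyclocondensation (formal ketene–aldehyde [2+2]), in which the alkaloid-bound enolate of methylketene adds to the lithium-activated aldehyde through a closed transition state to give the cis lactone and set both C3 and C4 under catalyst control; the quinine-derived catalyst is the one expected to give (3R,4S), and its quinidine-derived pseudoenantiomer gives the antipode.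

**Step 5**
Reactants: 9 (3R,4S)-3-methyl-4-[3-methylidene-5-(2,6,6-trimethylcyclohex-1-en-1-yl)pentyl]oxetan-2-one
Product: 10 (3R,4S)-3-methyl-4-[3-methyl-3-(triethylsilylperoxy)-5-(2,6,6-trimethylcyclohex-1-en-1-yl)pentyl]oxetan-2-one (C6 epimer pair)
Conditions: Co(thd)2 (10 mol%; thd = 2,2,6,6-tetramethylheptane-3,5-dionate), O2 (1 atm), Et3SiH (3 equiv), tBuOOH (cat.), ClCH2CH2Cl, rt
Reagents that add atoms: dioxygen, O=O; triethylsilane, CC[SiH](CC)CC
Why: Mukaiyama–Isayama hydroperoxysilylation, in which cobalt hydride transfers a hydrogen atom to the terminal CH2 (forming the C6 methyl), the tertiary radical is trapped by O2 and the peroxide is silylated, while the hindered tetrasubstituted ring alkene and the lactone are untouched; the new C6 centre forms without facial control.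

**Step 6**
Reactants: 10 (3R,4S)-3-methyl-4-[3-methyl-3-(triethylsilylperoxy)-5-(2,6,6-trimethylcyclohex-1-en-1-yl)pentyl]oxetan-2-one (C6 epimer pair)
Product: 13 methyl (2R)-2-[(3R,6R)-6-methyl-6-[2-(2,6,6-trimethylcyclohex-1-en-1-yl)ethyl]-1,2-dioxan-3-yl]propanoate, via tetrabutylammonium alkylperoxide 11 (not isolated), via tetrabutylammonium dioxane carboxylate 12 (not isolated)
Conditions: Bu4NF (1.1 equiv, dried over 4 Å molecular sieves), THF (0.01 M), −40 → 0 °C; then MeI (5 equiv), 0 °C → rt; SiO2 chromatography to separate 13 from its 6S epimer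
Reagents that add atoms: iodomethane, CI
Why: Proposed new method: fluoride cleaves the O–Si bond and the naked tertiary alkylperoxide anion, held four atoms away, attacks the lactone C4 from the back in a 6-exo-tet SN2 opening (alkyl–oxygen cleavage driven by about 23 kcal/mol of ring strain, carboxylate as leaving group), which closes the 1,2-dioxane and inverts lactone C4 (S) into the C3 (R) centre while C2 and C6 are untouched, so each C6 epimer of 10 gives its own dioxane and the 6R product is isolated by chromatography; attack at the acyl carbon would need an eight-membered ring, and E1cB loss of the β-oxygen is shut off because the lactone C4–O bond lies orthogonal to the enolate π system; the closest known reactions are SN2 openings of β-lactones at C4 by azide, thiolate or sulfonamide anions with inversion, and 6-exo cyclisations of hydroperoxides onto epoxides or mesylates.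

**Step 7**
Reactants: 13 methyl (2R)-2-[(3R,6R)-6-methyl-6-[2-(2,6,6-trimethylcyclohex-1-en-1-yl)ethyl]-1,2-dioxan-3-yl]propanoate
Product: 14 diacarperoxide A [methyl (2R)-2-[(3R,6R)-6-methyl-6-[2-(2,6,6-trimethyl-3-oxocyclohex-1-en-1-yl)ethyl]-1,2-dioxan-3-yl]propanoate]
Conditions: CrO3 (15 equiv), 3,5-dimethylpyrazole (15 equiv), CH2Cl2, −20 °C
Reagents that add atoms: chromium trioxide, O=[Cr](=O)=O
Why: CrO3–3,5-dimethylpyrazole allylic oxidation, expected at the ring CH2 next to the methyl-bearing alkene carbon because the side-chain allylic CH2 is shielded by the adjacent gem-dimethyl carbon; the dialkyl peroxide and ester should be inert to hexavalent chromium at −20 °C and no stereocenter is touched.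

**Compound list**
1 | dihydro-β-ionone, 4-(2,6,6-trimethylcyclohex-1-en-1-yl)butan-2-one | CC(=O)CCC1=C(C)CCCC1(C)C | starting material
2 | ethyl bromoacetate | CCOC(=O)CBr | starting material
3 | lithium 4-(2,6,6-trimethylcyclohex-1-en-1-yl)but-1-en-2-olate (not isolated) | [Li]OC(=C)CCC1=C(C)CCCC1(C)C | intermediate
4 | ethyl 4-oxo-6-(2,6,6-trimethylcyclohex-1-en-1-yl)hexanoate | CCOC(=O)CCC(=O)CCC1=C(C)CCCC1(C)C | intermediate
5 | ethyl 4-methylidene-6-(2,6,6-trimethylcyclohex-1-en-1-yl)hexanoate | CCOC(=O)CCC(=C)CCC1=C(C)CCCC1(C)C | intermediate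
6 | diisobutylaluminium hemiacetal of 5, [1-ethoxy-4-methylidene-6-(2,6,6-trimethylcyclohex-1-en-1-yl)hexoxy]bis(2-methylpropyl)aluminium (not isolated) | CCOC(O[Al](CC(C)C)CC(C)C)CCC(=C)CCC1=C(C)CCCC1(C)C | intermediate
7 | 4-methylidene-6-(2,6,6-trimethylcyclohex-1-en-1-yl)hexanal | O=CCCC(=C)CCC1=C(C)CCCC1(C)C | intermediate
8 | propanoyl chloride | CCC(=O)Cl | starting material
9 | (3R,4S)-3-methyl-4-[3-methylidene-5-(2,6,6-trimethylcyclohex-1-en-1-yl)pentyl]oxetan-2-one | O=C1[C@H](C)[C@H](CCC(=C)CCC2=C(C)CCCC2(C)C)O1 | intermediate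
10 | (3R,4S)-3-methyl-4-[3-methyl-3-(triethylsilylperoxy)-5-(2,6,6-trimethylcyclohex-1-en-1-yl)pentyl]oxetan-2-one, C6 epimer pair | O=C1[C@H](C)[C@H](CCC(C)(OO[Si](CC)(CC)CC)CCC2=C(C)CCCC2(C)C)O1 | intermediate
11 | tetrabutylammonium salt of the alkylperoxide anion formed from 10 by loss of the triethylsilyl group, C6 epimer pair (not isolated) | O=C1[C@H](C)[C@H](CCC(C)(O[O-])CCC2=C(C)CCCC2(C)C)O1.CCCC[N+](CCCC)(CCCC)CCCC | intermediate
12 | tetrabutylammonium (2R)-2-[(3R)-6-methyl-6-[2-(2,6,6-trimethylcyclohex-1-en-1-yl)ethyl]-1,2-dioxan-3-yl]propanoate, C6 epimer pair (not isolated) | [O-]C(=O)[C@H](C)[C@H]1CCC(C)(CCC2=C(C)CCCC2(C)C)OO1.CCCC[N+](CCCC)(CCCC)CCCC | intermediate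
13 | methyl (2R)-2-[(3R,6R)-6-methyl-6-[2-(2,6,6-trimethylcyclohex-1-en-1-yl)ethyl]-1,2-dioxan-3-yl]propanoate | COC(=O)[C@H](C)[C@H]1CC[C@@](C)(CCC2=C(C)CCCC2(C)C)OO1 | intermediate
14 | diacarperoxide A, methyl (2R)-2-[(3R,6R)-6-methyl-6-[2-(2,6,6-trimethyl-3-oxocyclohex-1-en-1-yl)ethyl]-1,2-dioxan-3-yl]propanoate | COC(=O)[C@H](C)[C@H]1CC[C@@](C)(CCC2=C(C)C(=O)CCC2(C)C)OO1 | target

**Totals**
Total step count: 7. Longest linear sequence: 7 steps (from 1).

**Three steps most likely to fail**

Step 6 (the proposed new ring closure). The risks are intermolecular acyl attack by the peroxide anion, lactone hydrolysis by wet fluoride, a sluggish SN2 at the secondary lactone carbon, and base-induced retro-oxa-Michael opening of the β-peroxy ester once it is methylated. The fallback uses known chemistry; it sets out from 9 and comes back at 13. LiBH4 in THF opens the lactone reductively to (2S,3S)-2-methyl-6-methylidene-8-(2,6,6-trimethylcyclohex-1-en-1-yl)octane-1,3-diol F1. Silylation with tBuPh2SiCl and imidazole protects the primary hydroxyl and gives the primary tert-butyldiphenylsilyl ether F2. MeSO2Cl and Et3N give the secondary mesylate F3, which has no acidifying carbonyl next to it and so cannot eliminate by E1cB. The Co(thd)2/O2/Et3SiH conditions of step 5 then give the triethylsilyl peroxide mesylate F4 as a C6 epimer pair. Excess Bu4NF frees the peroxide anion, which displaces the mesylate in a known 6-exo-tet SN2 cyclisation with inversion; the same reagent removes the silyl ether and gives the dioxane primary alcohol F5. 2,2,6,6-Tetramethylpiperidin-1-oxyl with PhI(OAc)2 in MeCN/H2O oxidises this to the dioxane propanoic acid F6. Me3SiCHN2 in MeOH/toluene gives the methyl ester, and chromatography separates 13 from its 6S epimer.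

Step 7 (late allylic oxidation). The risks are attack at the side-chain allylic CH2 or the ring methyl, over-oxidation, and loss of the peroxide. The fallback sets out from 13 and comes back at 14. Radical bromination with N-bromosuccinimide (PhCF3, visible light, 0 °C) functionalises the ring allylic CH2 and gives the allylic bromide F7 as a mixture at the C–Br carbon. Oxidation of this bromide with N-methylmorpholine N-oxide in MeCN at rt (a Kornblum-type oxidation) gives 14.

Step 4 (asymmetric cyclocondensation). The risks are that the sense or level of induction is not as expected, or that conversion is low with this aldehyde. The fallback sets out from 7 and comes back at 9. An Evans syn aldol of 7 with (R)-4-benzyl-3-propanoyl-1,3-oxazolidin-2-one (Bu2BOTf, iPr2NEt, CH2Cl2, −78 → 0 °C) gives the syn aldol adduct F8. LiOH/H2O2 in THF/H2O removes the auxiliary and gives the (2R,3S)-β-hydroxy acid F9. PhSO2Cl in pyridine at 0 °C lactonises it by carboxyl activation, with retention at the carbinol carbon, to the cis-lactone 9.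

**Further compounds**
F1 | step 6 | (2S,3S)-2-methyl-6-methylidene-8-(2,6,6-trimethylcyclohex-1-en-1-yl)octane-1,3-diol | OC[C@H](C)[C@@H](O)CCC(=C)CCC1=C(C)CCCC1(C)C
F2 | step 6 | (2S,3S)-1-[(tert-butyldiphenylsilyl)oxy]-2-methyl-6-methylidene-8-(2,6,6-trimethylcyclohex-1-en-1-yl)octan-3-ol | CC(C)(C)[Si](OC[C@H](C)[C@@H](O)CCC(=C)CCC1=C(C)CCCC1(C)C)(c1ccccc1)c1ccccc1
F3 | step 6 | (2S,3S)-1-[(tert-butyldiphenylsilyl)oxy]-2-methyl-6-methylidene-8-(2,6,6-trimethylcyclohex-1-en-1-yl)octan-3-yl methanesulfonate | CC(C)(C)[Si](OC[C@H](C)[C@@H](OS(C)(=O)=O)CCC(=C)CCC1=C(C)CCCC1(C)C)(c1ccccc1)c1ccccc1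
F4 | step 6 | (2S,3S)-1-[(tert-butyldiphenylsilyl)oxy]-2,6-dimethyl-6-(triethylsilylperoxy)-8-(2,6,6-trimethylcyclohex-1-en-1-yl)octan-3-yl methanesulfonate, C6 epimer pair | CC(C)(C)[Si](OC[C@H](C)[C@@H](OS(C)(=O)=O)CCC(C)(OO[Si](CC)(CC)CC)CCC1=C(C)CCCC1(C)C)(c1ccccc1)c1ccccc1
F5 | step 6 | (2S)-2-[(3R)-6-methyl-6-[2-(2,6,6-trimethylcyclohex-1-en-1-yl)ethyl]-1,2-dioxan-3-yl]propan-1-ol, C6 epimer pair | OC[C@H](C)[C@H]1CCC(C)(CCC2=C(C)CCCC2(C)C)OO1
F6 | step 6 | (2R)-2-[(3R)-6-methyl-6-[2-(2,6,6-trimethylcyclohex-1-en-1-yl)ethyl]-1,2-dioxan-3-yl]propanoic acid, C6 epimer pair | OC(=O)[C@H](C)[C@H]1CCC(C)(CCC2=C(C)CCCC2(C)C)OO1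
F7 | step 7 | methyl (2R)-2-[(3R,6R)-6-[2-(3-bromo-2,6,6-trimethylcyclohex-1-en-1-yl)ethyl]-6-methyl-1,2-dioxan-3-yl]propanoate, mixture at the C–Br carbon | COC(=O)[C@H](C)[C@H]1CC[C@@](C)(CCC2=C(C)C(Br)CCC2(C)C)OO1
F8 | step 4 | (4R)-4-benzyl-3-[(2R,3S)-3-hydroxy-2-methyl-6-methylidene-8-(2,6,6-trimethylcyclohex-1-en-1-yl)octanoyl]-1,3-oxazolidin-2-one | O=C1OC[C@@H](Cc2ccccc2)N1C(=O)[C@H](C)[C@@H](O)CCC(=C)CCC3=C(C)CCCC3(C)C
F9 | step 4 | (2R,3S)-3-hydroxy-2-methyl-6-methylidene-8-(2,6,6-trimethylcyclohex-1-en-1-yl)octanoic acid | OC(=O)[C@H](C)[C@@H](O)CCC(=C)CCC1=C(C)CCCC1(C)C
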